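**Retrosynthetic overview**

1. Locants: abietane numbering (C1–C20) for the diterpenoid half, primes (C1'–C6') for the bicyclo[3.1.0]hexane, C2' being the spiro carbon. The target is the enol tautomer of an 11,12-o-quinone, so it is cut back to the C12 phenol 31 (IBX, last step).
2. The spiro cyclopentanone C7–C(=O)–C2'–C14–C8 is closed by a carbonylative Heck reaction of a C7 enol triflate onto a 14-(bicyclo[3.1.0]hex-2-en-2-yl) group. That aryl–alkenyl bond comes from a Suzuki coupling of aryl bromide 12 with boronate 24.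
3. Ring B is cut at C5–C6 and C9–C10. Enabling feature: C7 can stand at the ketone level, so C6 is the α-carbon of an aryl methyl ketone, C9 is the free ortho carbon of ring C, and the C5–C10 edge of ring A is the double bond of 1,3,3-trimethylcyclohexene. An oxidative radical [4+2] annulation joins these two nucleophilic partners and gives the whole A/B/C tricycle.
4. Boronate 24: side-chain stereocentre by organocatalytic Michael addition, E-alkene by cross-metathesis with an (R)-epoxyalkene, bicyclo[3.1.0]hexane by intramolecular cyclopropanation of the lithiated epoxide.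
5. Ring order: C (purchased arene) → B with A attached (step 6) → cyclopropane and cyclopentane of the sesquiterpenoid half (step 13) → spiro cyclopentanone (step 19) → quinone methide (step 23).

Key step: step 6

Assumption: the hydroxy-quinone methide written for the target is the thermodynamic tautomer of the 11,12-o-quinone that carries C7–H, so it forms from that quinone by enolisation.

**Route**

Step 1
Reactants: 1 3-bromoanisole
Product: 3 2-(2-bromo-6-methoxyphenyl)propan-2-ol, via (2-bromo-6-methoxyphenyl)lithium 2 (not isolated)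
Conditions: LDA, THF, −78 °C; acetone, −78 °C to rt; H2O
Reagents that add atoms: acetone CC(C)=O
Why: Directed ortho-lithiation at the carbon flanked by bromine and methoxy (held at −78 °C so that lithium bromide is not eliminated to an aryne) and 1,2-addition of the aryllithium to acetone place the future isopropyl carbon between the two substituents.

Step 2
Reactants: 3 2-(2-bromo-6-methoxyphenyl)propan-2-ol
Product: 4 1-bromo-2-isopropyl-3-methoxybenzene
Conditions: Et3SiH, CF3CO2H, CH2Cl2, 0 °C to rt
Reagents that add atoms: none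
Why: Ionic hydrogenation (Kursanov–Parnes reduction) of the tertiary benzylic alcohol through its cumyl-type cation should give the isopropyl group without touching the aryl bromide.

Step 3
Reactants: 4 1-bromo-2-isopropyl-3-methoxybenzene
Product: 5 1-(2-bromo-3-isopropyl-4-methoxyphenyl)ethan-1-one
Conditions: AcCl, AlCl3, CH2Cl2, 0 °C
Reagents that add atoms: acetyl chloride CC(Cl)=O
Why: Friedel–Crafts acylation goes para to the methoxy group (the ortho position is shielded by the O-methyl, which turns away from the isopropyl group), which places the acetyl group next to the bromine as required for C8 and C14.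

Step 4
Reactants: 6 2,2,6-trimethylcyclohexan-1-one
Product: 8 2,6,6-trimethylcyclohex-1-en-1-yl trifluoromethanesulfonate, via lithium enolate 7 (not isolated)
Conditions: LDA, THF, −78 to 0 °C; PhNTf2, 0 °C to rt
Reagents that add atoms: N-phenylbis(trifluoromethanesulfonimide) O=S(=O)(N(c1ccccc1)S(=O)(=O)C(F)(F)F)C(F)(F)F
Why: The ketone has a single enolisable position, so deprotonation and O-triflation of the lithium enolate can give only the tetrasubstituted enol triflate.

Step 5
Reactants: 8 2,6,6-trimethylcyclohex-1-en-1-yl trifluoromethanesulfonate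
Product: 9 1,3,3-trimethylcyclohex-1-ene
Conditions: Pd(OAc)2 (2 mol %), PPh3, Bu3N, HCO2H, DMF, 60 °C
Reagents that add atoms: none
Why: Palladium-catalysed transfer hydrogenolysis of the enol triflate with formate (oxidative addition, formate exchange, decarboxylation, reductive elimination) should give the trisubstituted alkene without double-bond migration.

Step 6
Reactants: 5 1-(2-bromo-3-isopropyl-4-methoxyphenyl)ethan-1-one; 9 1,3,3-trimethylcyclohex-1-ene
Product: 10 (±)-trans-14-bromo-12-methoxyabieta-8,11,13-trien-7-one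
Conditions: Mn(OAc)3·2H2O (2.4 equiv, added in portions), 9 (5 equiv), AcOH, 80 °C, Ar
Reagents that add atoms: none
Why: The manganese enolate of 5 collapses to the electrophilic α-keto radical at C6, which adds to the less substituted alkene carbon of 9 (C5) and gives the tertiary C10 radical; this nucleophilic radical attacks C9, the only free carbon ortho to the carbonyl, and the cyclohexadienyl radical is oxidised by a second equivalent of trivalent manganese and rearomatises. The closest known reaction type is the Mn(OAc)3-mediated α-tetralone synthesis from aryl methyl ketones and alkenes, together with the manganese-based tandem radical cyclisations that end on an arene. Ring B closes as a six-membered ring by homolytic aromatic substitution (6-endo ortho attack on the C8=C9 edge of ring C, the 5-exo ipso mode being disfavoured by the spiro strain and the flanking bromine). C5 and C10 are set relative to each other in this closure: with the C5 side chain equatorial on the chair of ring A, the aryl ketone reaches the equatorial lobe at C10, which avoids a syn-axial clash with the axial C4 methyl and should give the trans A/B fusion, as in the cationic closure of the same carbon skeleton; the product is racemic and is resolved in step 7. The addition regiochemistry follows radical stability, the C14 bromine secures the site of attack on the arene, and portionwise addition of the oxidant keeps its stationary concentration low so that ring closure can outrun oxidation of the tertiary radical.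

Step 7
Reactants: 10 (±)-trans-14-bromo-12-methoxyabieta-8,11,13-trien-7-one
Product: 11 (5S,7S,10S)-14-bromo-12-methoxyabieta-8,11,13-trien-7-ol
Conditions: (R)-2-methyl-CBS-oxazaborolidine (20 mol %), BH3·SMe2 (0.7 equiv), THF, −20 °C; MeOH; chromatography
Reagents that add atoms: none
Why: Corey–Bakshi–Shibata reduction under reagent control turns both enantiomers of 10 into (7S)-alcohols, so the (5S,10S) enantiomer gives 11 (7β-OH, hydride from the face anti to the axial C10 methyl, the matched case) and the (5R,10R) enantiomer gives the (5R,7S,10R) diastereomer, which is removed by chromatography and discarded.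

Step 8
Reactants: 11 (5S,7S,10S)-14-bromo-12-methoxyabieta-8,11,13-trien-7-ol
Product: 12 (5S,10S)-14-bromo-12-methoxyabieta-8,11,13-trien-7-one
Conditions: Dess–Martin periodinane, NaHCO3, CH2Cl2, rt
Reagents that add atoms: none
Why: Dess–Martin oxidation returns the now enantiopure aryl ketone without affecting the C5 and C10 stereocentres, which are not enolisable from C7.

Step 9
Reactants: 13 3-methylbutanal; 14 but-3-en-2-one
Product: 15 (2S)-2-isopropyl-5-oxohexanal
Conditions: (S)-2-(methoxydiphenylmethyl)pyrrolidine (5 mol %), ethyl 3,4-dihydroxybenzoate (20 mol %), neat, 4 °C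
Reagents that add atoms: none
Why: Enamine-catalysed asymmetric Michael addition of the aldehyde to the enone, in which the diphenyl(methoxy)methyl group shields one face of the E-enamine, should set the (S) stereocentre that ends as the isopropyl-bearing carbon of the side chain.

Step 10
Reactants: 15 (2S)-2-isopropyl-5-oxohexanal
Product: 16 (5S)-5-isopropylhept-6-en-2-one
Conditions: Ph3PCH3Br, KHMDS, THF, −78 to 0 °C
Reagents that add atoms: methylenetriphenylphosphorane C=P(c1ccccc1)(c1ccccc1)c1ccccc1
Why: Wittig methylenation with one equivalent of the unstabilised ylide at low temperature is selective for the aldehyde over the methyl ketone and is fast enough to avoid epimerisation of the α-stereocentre.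

Step 11
Reactants: 16 (5S)-5-isopropylhept-6-en-2-one
Product: 17 2-[(3S)-3-isopropylpent-4-en-1-yl]-2-methyl-1,3-dioxolane
Conditions: ethylene glycol, PPTS (cat.), benzene, reflux, Dean–Stark
Reagents that add atoms: ethane-1,2-diol OCCO
Why: Acid-catalysed ketalisation with azeotropic removal of water protects the methyl ketone against the strong bases of steps 13, 15 and 18.

Step 12
Reactants: 17 2-[(3S)-3-isopropylpent-4-en-1-yl]-2-methyl-1,3-dioxolane; 18 (2R)-2-(but-3-en-1-yl)oxirane
Product: 19 (2R)-2-[(3E,5S)-5-isopropyl-7-(2-methyl-1,3-dioxolan-2-yl)hept-3-en-1-yl]oxirane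
Conditions: 18 (3 equiv), second-generation Hoveyda–Grubbs catalyst (5 mol %), CH2Cl2, 40 °C
Reagents that add atoms: none
Why: Olefin cross-metathesis between the α-branched terminal alkene (slow to homodimerise) and an excess of the unhindered epoxyalkene should give the E-disubstituted alkene, the terminal epoxide being inert to the ruthenium carbene.

Step 13
Reactants: 19 (2R)-2-[(3E,5S)-5-isopropyl-7-(2-methyl-1,3-dioxolan-2-yl)hept-3-en-1-yl]oxirane
Product: 20 (1S,2R,5S,6S)-6-[(3S)-2-methyl-5-(2-methyl-1,3-dioxolan-2-yl)pentan-3-yl]bicyclo[3.1.0]hexan-2-ol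
Conditions: LTMP (from 2,2,6,6-tetramethylpiperidine and n-BuLi, 2.2 equiv), t-BuOMe, 0 °C to rt; H2O
Reagents that add atoms: none
Why: Lithiation of the terminal epoxide trans to its substituent gives a lithium carbenoid that cyclopropanates the tethered alkene intramolecularly (a known route to bicyclo[3.1.0]hexan-2-ols), stereospecifically for the E-alkene (side chain exo at C6') and with the alkoxide trans to the cyclopropane, so that the (R)-epoxide centre fixes C1', C5' and C6'.

Step 14
Reactants: 20 (1S,2R,5S,6S)-6-[(3S)-2-methyl-5-(2-methyl-1,3-dioxolan-2-yl)pentan-3-yl]bicyclo[3.1.0]hexan-2-ol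
Product: 21 (1S,5S,6S)-6-[(3S)-2-methyl-5-(2-methyl-1,3-dioxolan-2-yl)pentan-3-yl]bicyclo[3.1.0]hexan-2-one
Conditions: Dess–Martin periodinane, NaHCO3, CH2Cl2, rt
Reagents that add atoms: none
Why: Dess–Martin oxidation of the secondary alcohol gives the bicyclic ketone, whose only stereocentre next to the carbonyl is a cyclopropane bridgehead that does not epimerise.

Step 15
Reactants: 21 (1S,5S,6S)-6-[(3S)-2-methyl-5-(2-methyl-1,3-dioxolan-2-yl)pentan-3-yl]bicyclo[3.1.0]hexan-2-one
Product: 23 (1S,5S,6S)-6-[(3S)-2-methyl-5-(2-methyl-1,3-dioxolan-2-yl)pentan-3-yl]bicyclo[3.1.0]hex-2-en-2-yl trifluoromethanesulfonate, via potassium enolate 22 (not isolated)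
Conditions: KHMDS, THF, −78 °C; PhNTf2, −78 to 0 °C
Reagents that add atoms: N-phenylbis(trifluoromethanesulfonimide) O=S(=O)(N(c1ccccc1)S(=O)(=O)C(F)(F)F)C(F)(F)F
Why: The ketone can enolise only towards C3' (the other α-carbon is the cyclopropane bridgehead), so kinetic deprotonation and O-triflation give a single enol triflate.

Step 16
Reactants: 23 (1S,5S,6S)-6-[(3S)-2-methyl-5-(2-methyl-1,3-dioxolan-2-yl)pentan-3-yl]bicyclo[3.1.0]hex-2-en-2-yl trifluoromethanesulfonate
Product: 24 2-{(1S,5S,6S)-6-[(3S)-2-methyl-5-(2-methyl-1,3-dioxolan-2-yl)pentan-3-yl]bicyclo[3.1.0]hex-2-en-2-yl}-4,4,5,5-tetramethyl-1,3,2-dioxaborolane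
Conditions: B2pin2, PdCl2(PPh3)2 (3 mol %), PPh3, KOPh, toluene, 50 °C
Reagents that add atoms: bis(pinacolato)diboron CC1(C)OB(OC1(C)C)B1OC(C)(C)C(C)(C)O1
Why: Miyaura borylation of the alkenyl triflate (oxidative addition, transmetalation with the phenoxide-activated diboron, reductive elimination) should give the alkenyl boronate with the cyclopropane intact.

Step 17
Reactants: 12 (5S,10S)-14-bromo-12-methoxyabieta-8,11,13-trien-7-one; 24 alkenyl boronate
Product: 25 (5S,10S)-14-{(1S,5S,6S)-6-[(3S)-2-methyl-5-(2-methyl-1,3-dioxolan-2-yl)pentan-3-yl]bicyclo[3.1.0]hex-2-en-2-yl}-12-methoxyabieta-8,11,13-trien-7-one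
Conditions: Pd(OAc)2 (5 mol %), SPhos (10 mol %), K3PO4, toluene/H2O, 90 °C
Reagents that add atoms: none
Why: Suzuki–Miyaura coupling with a bulky, electron-rich biarylphosphine ligand is the established way to join a di-ortho-substituted aryl bromide to a 1-cycloalkenyl boronate, and no stereocentre is involved.

Step 18
Reactants: 25 14-alkenyl 7-ketone
Product: 27 (5S,10S)-14-{bicyclo[3.1.0]hex-2-en-2-yl unit of 25}-12-methoxyabieta-6,8,11,13-tetraen-7-yl trifluoromethanesulfonate, via potassium dienolate 26 (not isolated)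
Conditions: KHMDS, THF, −78 °C; PhNTf2, −78 to 0 °C
Reagents that add atoms: N-phenylbis(trifluoromethanesulfonimide) O=S(=O)(N(c1ccccc1)S(=O)(=O)C(F)(F)F)C(F)(F)F
Why: C6 is the only enolisable position of the aryl ketone, so the potassium dienolate is O-triflated to the dienyl triflate that carries the C6=C7 bond.

Step 19
Reactants: 27 C7 dienyl triflate
Product: 28 spiro dienone (C7–C(=O)–C2' ring closed; C6=C7 alkene; C3'=C4' alkene; ketal in place; methyl ether in place)
Conditions: Pd(OAc)2 (10 mol %), dppf (12 mol %), CO (10 atm), 1,2,2,6,6-pentamethylpiperidine, DMA, 85 °C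
Reagents that add atoms: carbon monoxide [C-]#[O+]
Why: Carbonylative Heck cyclisation (cyclic acylpalladation): oxidative addition to the enol triflate, CO insertion and 5-exo syn-addition of the acylpalladium to the trisubstituted C2'=C3' alkene from the face anti to the cyclopropane should create the spiro carbon with the ring-C carbon syn and the carbonyl anti to the cyclopropane, and β-hydride elimination towards C4' ends the cycle.

Step 20
Reactants: 28 spiro dienone
Product: 29 spiro enone with saturated cyclopentane ring of the bicyclo[3.1.0]hexane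
Conditions: KO2CN=NCO2K (10 equiv), AcOH (20 equiv, slow addition), pyridine/MeOH, rt
Reagents that add atoms: none
Why: Diimide, set free from dipotassium azodicarboxylate and acetic acid, reduces the strained cis-disubstituted C3'=C4' alkene by concerted syn hydrogen transfer without hydrogenolysis of the adjacent cyclopropane, leaves the trisubstituted, conjugated C6=C7 bond, and involves no hydrazide that could condense with the ring ketone.

Step 21
Reactants: 29 spiro enone
Product: 30 spiro ketone with C6H2 and C7–H (C7 epimers)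
Conditions: [(Ph3P)CuH]6 (0.4 equiv), benzene, H2O (2 equiv), rt
Reagents that add atoms: none
Why: Copper hydride conjugate reduction of the enone delivers hydride to C6 and protonates the copper enolate at C7, whose configuration is inconsequential because C7 becomes sp2 again in step 23.

Step 22
Reactants: 30 spiro ketone
Product: 31 C12 phenol with free side-chain methyl ketone
Conditions: BBr3 (4 equiv), CH2Cl2, −78 to 0 °C; H2O
Reagents that add atoms: none
Why: Boron tribromide cleaves the aryl methyl ether and the dioxolane in one operation at low temperature, while the unactivated cyclopropane and the ketones should be left intact.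

Step 23
Reactants: 31 C12 phenol
Product: 33 target CNP0140364.1, via o-quinone 32 (not isolated)
Conditions: IBX (1.1 equiv), DMF, rt, Ar, dark
Reagents that add atoms: 2-iodoxybenzoic acid (IBX) O=C1OI(=O)(O)c2ccccc12
Why: IBX oxygenates the phenol at C11, its only free ortho position, to the 11,12-o-quinone, whose C7–H (α to the ketone and vinylogous to the quinone) enolises to the hydroxy-p-quinone methide, so both C7 epimers of 31 converge on the target and no other stereocentre is touched.

**Compound list**

1 | 3-bromoanisole | COc1cccc(Br)c1 | starting material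
2 | (2-bromo-6-methoxyphenyl)lithium | [Li]c1c(Br)cccc1OC | intermediate
3 | 2-(2-bromo-6-methoxyphenyl)propan-2-ol | COc1cccc(Br)c1C(C)(C)O | intermediate
4 | 1-bromo-2-isopropyl-3-methoxybenzene | COc1cccc(Br)c1C(C)C | intermediate
5 | 1-(2-bromo-3-isopropyl-4-methoxyphenyl)ethan-1-one | CC(=O)c1ccc(OC)c(C(C)C)c1Br | intermediate
6 | 2,2,6-trimethylcyclohexan-1-one (racemic) | CC1CCCC(C)(C)C1=O | starting material
7 | lithium 2,6,6-trimethylcyclohex-1-en-1-olate | [Li+].[O-]C1=C(C)CCCC1(C)C | intermediate
8 | 2,6,6-trimethylcyclohex-1-en-1-yl trifluoromethanesulfonate | CC1=C(OS(=O)(=O)C(F)(F)F)C(C)(C)CCC1 | intermediate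
9 | 1,3,3-trimethylcyclohex-1-ene | CC1=CC(C)(C)CCC1 | intermediate
10 | (±)-trans-14-bromo-12-methoxyabieta-8,11,13-trien-7-one (racemate; the (5S,10S) enantiomer is drawn) | CC(C)c1c(OC)cc2c(c1Br)C(=O)C[C@@H]1[C@]2(C)CCCC1(C)C | intermediate
11 | (5S,7S,10S)-14-bromo-12-methoxyabieta-8,11,13-trien-7-ol | CC(C)c1c(OC)cc2c(c1Br)[C@@H](O)C[C@@H]1[C@]2(C)CCCC1(C)C | intermediate
12 | (5S,10S)-14-bromo-12-methoxyabieta-8,11,13-trien-7-one | CC(C)c1c(OC)cc2c(c1Br)C(=O)C[C@@H]1[C@]2(C)CCCC1(C)C | intermediate
13 | 3-methylbutanal | CC(C)CC=O | starting material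
14 | but-3-en-2-one (methyl vinyl ketone) | C=CC(C)=O | starting material
15 | (2S)-2-isopropyl-5-oxohexanal | CC(=O)CC[C@@H](C(C)C)C=O | intermediate
16 | (5S)-5-isopropylhept-6-en-2-one | CC(=O)CC[C@@H](C(C)C)C=C | intermediate
17 | 2-[(3S)-3-isopropylpent-4-en-1-yl]-2-methyl-1,3-dioxolane | CC1(CC[C@@H](C(C)C)C=C)OCCO1 | intermediate
18 | (2R)-2-(but-3-en-1-yl)oxirane | C=CCC[C@@H]1CO1 | starting material
19 | (2R)-2-[(3E,5S)-5-isopropyl-7-(2-methyl-1,3-dioxolan-2-yl)hept-3-en-1-yl]oxirane | CC1(CC[C@@H](C(C)C)/C=C/CC[C@@H]2CO2)OCCO1 | intermediate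
20 | (1S,2R,5S,6S)-6-[(3S)-2-methyl-5-(2-methyl-1,3-dioxolan-2-yl)pentan-3-yl]bicyclo[3.1.0]hexan-2-ol (side chain exo, OH trans to the cyclopropane) | CC1(CC[C@@H](C(C)C)[C@H]2[C@@H]3CC[C@@H](O)[C@@H]32)OCCO1 | intermediate
21 | (1S,5S,6S)-6-[(3S)-2-methyl-5-(2-methyl-1,3-dioxolan-2-yl)pentan-3-yl]bicyclo[3.1.0]hexan-2-one | CC1(CC[C@@H](C(C)C)[C@H]2[C@@H]3CCC(=O)[C@@H]32)OCCO1 | intermediate
22 | potassium enolate of 21 (bicyclo[3.1.0]hex-2-en-2-olate) | CC1(CC[C@@H](C(C)C)[C@H]2[C@@H]3CC=C([O-])[C@@H]32)OCCO1.[K+] | intermediate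
23 | (1S,5S,6S)-6-[(3S)-2-methyl-5-(2-methyl-1,3-dioxolan-2-yl)pentan-3-yl]bicyclo[3.1.0]hex-2-en-2-yl trifluoromethanesulfonate | CC1(CC[C@@H](C(C)C)[C@H]2[C@@H]3CC=C(OS(=O)(=O)C(F)(F)F)[C@@H]32)OCCO1 | intermediate
24 | 2-{(1S,5S,6S)-6-[(3S)-2-methyl-5-(2-methyl-1,3-dioxolan-2-yl)pentan-3-yl]bicyclo[3.1.0]hex-2-en-2-yl}-4,4,5,5-tetramethyl-1,3,2-dioxaborolane | CC1(CC[C@@H](C(C)C)[C@H]2[C@@H]3CC=C(B4OC(C)(C)C(C)(C)O4)[C@@H]32)OCCO1 | intermediate
25 | (5S,10S)-14-{(1S,5S,6S)-6-[(3S)-2-methyl-5-(2-methyl-1,3-dioxolan-2-yl)pentan-3-yl]bicyclo[3.1.0]hex-2-en-2-yl}-12-methoxyabieta-8,11,13-trien-7-one | CC(C)c1c(OC)cc2c(c1C3=CC[C@H]4[C@H]([C@@H](CCC5(C)OCCO5)C(C)C)[C@@H]34)C(=O)C[C@@H]6[C@]2(C)CCCC6(C)C | intermediate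
26 | potassium dienolate of 25 (O7 enolate, C6=C7) | CC(C)c1c(OC)cc2c(c1C3=CC[C@H]4[C@H]([C@@H](CCC5(C)OCCO5)C(C)C)[C@@H]34)C([O-])=C[C@@H]6[C@]2(C)CCCC6(C)C.[K+] | intermediate
27 | (5S,10S)-14-{(1S,5S,6S)-6-[(3S)-2-methyl-5-(2-methyl-1,3-dioxolan-2-yl)pentan-3-yl]bicyclo[3.1.0]hex-2-en-2-yl}-12-methoxyabieta-6,8,11,13-tetraen-7-yl trifluoromethanesulfonate | CC(C)c1c(OC)cc2c(c1C3=CC[C@H]4[C@H]([C@@H](CCC5(C)OCCO5)C(C)C)[C@@H]34)C(OS(=O)(=O)C(F)(F)F)=C[C@@H]6[C@]2(C)CCCC6(C)C | intermediate
28 | spiro dienone: (5S,10S)-12-methoxyabieta-6,8,11,13-tetraene with C7 and C14 bridged by C(=O)–C2' of the bicyclo[3.1.0]hex-3'-ene (C2' spiro, (2'R), ring-C carbon syn and carbonyl anti to the cyclopropane), ketal side chain at C6' | CC(C)c1c(OC)cc2c3c1[C@]4(C=C[C@H]5[C@H]([C@@H](CCC7(C)OCCO7)C(C)C)[C@@H]45)C(=O)C3=C[C@@H]6[C@]2(C)CCCC6(C)C | intermediate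
29 | spiro enone: as 28 with the bicyclo[3.1.0]hexane ring saturated ((1'S,2'R,5'S,6'S)), C6=C7 retained | CC(C)c1c(OC)cc2c3c1[C@]4(CC[C@H]5[C@H]([C@@H](CCC7(C)OCCO7)C(C)C)[C@@H]45)C(=O)C3=C[C@@H]6[C@]2(C)CCCC6(C)C | intermediate
30 | spiro ketone: (5S,10S)-12-methoxyabieta-8,11,13-triene with the C7–C(=O)–C2'–C14 cyclopentanone, ketal side chain (C7 epimer mixture) | CC(C)c1c(OC)cc2c3c1[C@]4(CC[C@H]5[C@H]([C@@H](CCC7(C)OCCO7)C(C)C)[C@@H]45)C(=O)C3C[C@@H]6[C@]2(C)CCCC6(C)C | intermediate
31 | C12 phenol: as 30 with 12-OH and the (3S)-2-methyl-6-oxoheptan-3-yl chain at C6' (C7 epimer mixture) | CC(C)c1c(O)cc2c3c1[C@]4(CC[C@H]5[C@H]([C@@H](CCC(C)=O)C(C)C)[C@@H]45)C(=O)C3C[C@@H]6[C@]2(C)CCCC6(C)C | intermediate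
32 | 11,12-o-quinone of 31 (abieta-8,13-diene-11,12-dione core, C7–H) | CC(C)C=1C(=O)C(=O)C2=C3C=1[C@]4(CC[C@H]5[C@H]([C@@H](CCC(C)=O)C(C)C)[C@@H]45)C(=O)C3C[C@@H]6[C@]2(C)CCCC6(C)C | intermediate
33 | CNP0140364.1: (5S,10S)-11-hydroxyabieta-7,9(11),13-trien-12-one with C7 and C14 bridged by C(=O)–C2' of the (1'S,2'R,5'S,6'S)-bicyclo[3.1.0]hexane that carries the (3S)-2-methyl-6-oxoheptan-3-yl chain at C6' | CC(=O)CC[C@@H](C(C)C)[C@H]1[C@@H]2CC[C@@]3(C(=O)C4=C5C3=C(C(C)C)C(=O)C(O)=C5[C@@]3(C)CCCC(C)(C)[C@@H]3C4)[C@@H]21 | target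

**Step count and risks**

Total step count: 23. Longest linear sequence: 15 steps (steps 9–16, then 17–23, from 3-methylbutanal).

Steps most likely to fail:

Step 6. The tertiary C10 radical may be oxidised by trivalent manganese to the cation (then elimination or closure through the carbonyl oxygen) before it reaches the arene; the α-keto radical may add too slowly to the alkene carbon next to the quaternary centre; or the ring may close to the cis-fused isomer. Fallback, a classical cationic assembly that makes the two bonds in separate steps and sets out from 5: ketone 5 is converted through its enol phosphate, diethyl 1-(2-bromo-3-isopropyl-4-methoxyphenyl)vinyl phosphate F1 (LDA, ClP(O)(OEt)2, then more LDA), into 2-bromo-1-ethynyl-3-isopropyl-4-methoxybenzene F2. Deprotonation with EtMgBr gives [(2-bromo-3-isopropyl-4-methoxyphenyl)ethynyl]magnesium bromide F3, which adds to ketone 6 to give 1-[(2-bromo-3-isopropyl-4-methoxyphenyl)ethynyl]-2,2,6-trimethylcyclohexan-1-ol F4. Hydrogenation of the alkyne (H2, PtO2, EtOAc, aryl bromide retained) gives 1-[2-(2-bromo-3-isopropyl-4-methoxyphenyl)ethyl]-2,2,6-trimethylcyclohexan-1-ol F5. Cyclodehydration in polyphosphoric acid (hydride shift to the C10 cation, then Bogert–Cook-type Friedel–Crafts closure at C9, which is trans-selective for the 4,4,10-trimethyl system) gives (±)-trans-14-bromo-12-methoxyabieta-8,11,13-triene F6. Benzylic oxidation (CrO3, AcOH) comes back to the route at 10.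

Step 19. The alkenylpalladium may insert the alkene before taking up CO; palladium hydride may re-add and walk the double bond next to the cyclopropane, opening it; or the acyl group may be delivered to the wrong face. Fallback, a polarity-reversed acyl transfer that sets out from 25: Wittig homologation with methoxymethylenetriphenylphosphorane gives the 7-(methoxymethylidene) enol ether F7, which is hydrolysed on oxalic acid-doped wet silica (dioxolane retained) to the 7-carbaldehyde F8. NHC-catalysed intramolecular hydroacylation (triazolium precatalyst, DBU, dioxane, 100 °C) adds the acyl anion equivalent and its hydrogen syn across the C2'=C3' alkene from the face anti to the cyclopropane. This comes back to the route at 30, so steps 18–21 are bypassed.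

Step 13. The lithiated epoxide may undergo β-elimination or add the lithium amide instead of transferring the carbenoid to the hindered alkene, and the stereospecificity may be incomplete. Fallback, the diazoketone route, which sets out from 17: cross-metathesis with pent-4-enoic acid (second-generation Hoveyda–Grubbs catalyst) gives (4E,6S)-6-isopropyl-8-(2-methyl-1,3-dioxolan-2-yl)oct-4-enoic acid F9. Activation with isobutyl chloroformate and N-methylmorpholine gives the mixed carbonic anhydride F10, and diazomethane converts it into the diazoketone (5E,7S)-1-diazo-7-isopropyl-9-(2-methyl-1,3-dioxolan-2-yl)non-5-en-2-one F11. Intramolecular cyclopropanation with [Cu(MeCN)4]PF6 and a tert-butyl bis(oxazoline) ligand (monovalent copper carbenoid, E-alkene gives the exo side chain, ligand enantiomer chosen as the matched one) comes back to the route at 21, so steps 12–14 are bypassed.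

**Further compounds**

F1 | step 6 | diethyl 1-(2-bromo-3-isopropyl-4-methoxyphenyl)vinyl phosphate | C=C(OP(=O)(OCC)OCC)c1ccc(OC)c(C(C)C)c1Br
F2 | step 6 | 2-bromo-1-ethynyl-3-isopropyl-4-methoxybenzene | C#Cc1ccc(OC)c(C(C)C)c1Br
F3 | step 6 | [(2-bromo-3-isopropyl-4-methoxyphenyl)ethynyl]magnesium bromide | Br[Mg]C#Cc1ccc(OC)c(C(C)C)c1Br
F4 | step 6 | 1-[(2-bromo-3-isopropyl-4-methoxyphenyl)ethynyl]-2,2,6-trimethylcyclohexan-1-ol | CC1CCCC(C)(C)C1(O)C#Cc1ccc(OC)c(C(C)C)c1Br
F5 | step 6 | 1-[2-(2-bromo-3-isopropyl-4-methoxyphenyl)ethyl]-2,2,6-trimethylcyclohexan-1-ol | CC1CCCC(C)(C)C1(O)CCc1ccc(OC)c(C(C)C)c1Br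
F6 | step 6 | (±)-trans-14-bromo-12-methoxyabieta-8,11,13-triene (the (5S,10S) enantiomer is drawn) | CC(C)c1c(OC)cc2c(c1Br)CC[C@@H]1[C@]2(C)CCCC1(C)C
F7 | step 19 | 7-(methoxymethylidene) enol ether of 25 (E/Z mixture) | CC(C)c1c(OC)cc2c(c1C3=CC[C@H]4[C@H]([C@@H](CCC5(C)OCCO5)C(C)C)[C@@H]34)C(=COC)C[C@@H]6[C@]2(C)CCCC6(C)C
F8 | step 19 | 7-carbaldehyde homologue of 25 (C7 epimer mixture) | CC(C)c1c(OC)cc2c(c1C3=CC[C@H]4[C@H]([C@@H](CCC5(C)OCCO5)C(C)C)[C@@H]34)C(C=O)C[C@@H]6[C@]2(C)CCCC6(C)C
F9 | step 13 | (4E,6S)-6-isopropyl-8-(2-methyl-1,3-dioxolan-2-yl)oct-4-enoic acid | CC1(CC[C@@H](C(C)C)/C=C/CCC(=O)O)OCCO1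
F10 | step 13 | isobutyl carbonic anhydride of F9 | CC1(CC[C@@H](C(C)C)/C=C/CCC(=O)OC(=O)OCC(C)C)OCCO1
F11 | step 13 | (5E,7S)-1-diazo-7-isopropyl-9-(2-methyl-1,3-dioxolan-2-yl)non-5-en-2-one | CC1(CC[C@@H](C(C)C)/C=C/CCC(=O)C=[N+]=[N-])OCCO1
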